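**Remarks before the route**

- Assumption: the SMILES is read as (3R,5S,8S,9R,10R,13R)-3-bromolabd-14-ene-9,13-diol. In this isomer O9 and the C10 methyl (C20) are cis on ring B, and C11 and the C8 methyl (C17) lie on the other face.
- The lactone and the rearranged acid match in configuration: a 6R lactone with a 4,6-trans methyl gives 9R,10R. Three design points follow from the structures.
  - The ring closure is an exchange, not a contraction: lactone and carbocycle are both six-membered.
  - O9 enters the key step as a free hydroxyl that is silylated in the flask. An acetal on O9 would need acid at the end, and a 9,13-diol with a tertiary allylic C13–OH closes to the 9,13-ether under acid.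
  - A bromonium cyclization gives racemic C3, and no enantioselective version is established for a geranyl substrate of this kind. C3 is therefore resolved through a diastereomer pair in step 5.
- Ring A is built from geraniol as its tert-butyl carbonate, not from a geranate ester. The internal alkene is the better nucleophile, and the carbonate oxygen captures the C10 cation, so the cyclization should give one compound and not a set of double-bond isomers. The conjugated enal is then reached by oxidation and β-elimination.

## Structural features

The target is a trans-decalin (ring A = C1–C5, C10; ring B = C5–C10) carrying an equatorial bromine on C3 next to the gem-dimethyl carbon C4, an angular methyl on C10, a methyl on C8, and a tertiary hydroxyl plus a five-carbon chain (C11–C15, methyl C16) on C9. C8, C9 and C10 are three contiguous stereocentres, two of them fully substituted; C5 and C3 complete the ring set and C13, a tertiary allylic carbinol, is remote from all of them. On ring B, O9 is cis to C20, while C11 and C17 are on the opposite face; H5 is trans to C20 and the bromine is cis to it. Fragile groups are the neopentyl-type secondary bromide (elimination, Wagner–Meerwein shifts under Lewis acid, reduction), the tertiary allylic alcohol, and the 9,13-diol pair, which gives a tetrahydrofuran under acid. The real difficulty is the C9–C10 bond, which joins a fully substituted carbinol carbon to a quaternary ring-fusion carbon, together with a C3–Br centre that has no neighbouring handle. The key step uses the fact that C9 bears both an oxygen and C11: C9 can be the α-carbon of a lactone enolate with C11 as carbonyl. C10 is the methyl-bearing end of a ring A alkene C5=C10 that is allylic to a C6–O bond. The array C9=C11–O–C6–C5=C10 is thus set up for a [3,3] shift that makes C9–C10 and closes ring B.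

## Logic of the disconnections

33 to 32 and 30 (through 31): the O9–Si bond is cut last, and the C13 carbinol with the C14=C15 alkene is traced to a 13,14-epoxide bearing a leaving group on C15. No skeletal bond is cut; the reason is that remote C13 can only be set by reagent control, which an allylic-alcohol epoxidation provides. The demand is that the last steps stay non-acidic and that O9 is masked from 27 to 32, so that it cannot open the epoxide or the allylic carbinol.

30 to 29 to 27: C13–C16 and C14–C15 are cut, both being added across a terminal alkyne. This reduces the side chain to four carbons; the forward step must add syn so that the alkene is E, and must tolerate the bromide.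

27 to 23 and 24: C11–C12 is cut. C11 is a primary carbon next to a fully substituted one and can only be substituted as the CH2 of a 9,11-epoxide. The gain is that the chain comes from commercial 24; the demand is an SN2 opening at C11 that leaves the C9–O bond intact.

23 to 21 to 20 to 19: functional-group changes only (epoxide from the 9,11-diol, H5 from the C5=C6 alkene, CH2OH from CO2H). They lead back to the acid that the key step delivers. The hydrogen on C5 must arrive anti to C20.

19 to 15 (key disconnection): C9–C10 is cut and O–C6 is reconnected. Two adjacent fully substituted stereocentres and ring B are exchanged for a monocyclic lactone whose only controlling centres are C6 and C8. The forward step needs a boat transition state, heat, the 6R configuration and a C8 methyl trans to ring A.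

15 to 14 to 13: C9–O (enolate oxidation) and C8–C17 (conjugate addition) are cut. The C9 configuration is irrelevant; C8 must be set trans to the ring A substituent.

13 to 12 to 10 and 11: the C8=C9 alkene (metathesis) and the ester C–O bond are cut, leaving a homoallylic alcohol. The metathesis must ignore the tetrasubstituted ring alkene.

10 to 8 and 9: C6–C7 is cut. C6 is the one centre from which C9 and C10 derive, so it is set by reagent control. Because 8 is racemic, the same step turns its two enantiomers into 10 and the C3 epimer of 10, which must be separated.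

8 to 5 (through 6 and 7): the C5=C10 alkene is traced to a C10 hydroxyl and a C5 hydrogen, and the aldehyde to a primary alcohol. No skeletal bond is cut; the reason is that β-elimination from a defined aldol-type carbinol leads only to the conjugated alkene, whereas proton loss from a cation would give several double-bond isomers. The demand is that elimination is faster than retro-aldol opening of the ring.

5 to 4 to 3: the two hydroxyls are tied up as a cyclic carbonate, and C4–C5, C3–Br and C10–O are cut together (bromonium-induced cyclization ended by the carbonate oxygen). The gain is an acyclic precursor; the anti additions fix only the relative configuration, so C3 is racemic, and the carbonate must capture the C10 cation before a proton is lost.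

3 to 1 and 2: the carbonate C–O bond is cut, which leads to two commercial materials; the only demand is clean mono-acylation of the primary allylic alcohol.

## Other disconnections considered

Alternative 1: The cut is C9–C10 together with O9–C20, tracing 9-OH and the C20 methyl to the oxetane A2, which would come from the seco ketone A1 (ring A with an exocyclic C10=C20 methylene and a C9 ketone in the chain on C5). The forward step is a Paternò–Büchi photocycloaddition: the excited ketone oxygen adds to C20, and the tertiary C10 radical closes onto C9.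
- In its favour: a four-membered ring can only bridge cis, so the O9/C20 relation is built in; on this point it is the equal of the chosen plan, which enforces the same relation through its tether. Ring A of A1 keeps the C5 centre that a bromonium cyclization sets together with C3, so nothing has to be erased and rebuilt; here the alternative is the better.
- Against it: dialkyl ketone excited states are diverted by α-cleavage next to C8 and by γ-hydrogen abstraction from C6. The C5-to-C10 relation rests on the folding of a flexible chain, not on a sigmatropic transfer. The C–Br bond is at risk under irradiation. The oxetane must afterwards be opened reductively at a neopentyl CH2, and the vinyl group must be unmasked.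
- Comparison: both plans form C9–C10 intramolecularly, one by a stepwise biradical and one by a concerted thermal shift. A1 needs C5, C8 and C13 set independently before closure and several steps after it, so it should be longer and less certain.

Alternative 2: The cut removes C8 from ring B. The decalone A5 would come from the trans-fused hydrindanone A3 by insertion of the ethylidene unit of diazoethane A4 under Lewis acid catalysis, with migration of the C7 methylene. The side chain would then be added to the C9 ketone.
- In its favour: A5 is one C–C bond from the complete skeleton. A whole C11–C16 chain with C13 preset could be added as an organometallic; attack anti to the axial C20 would give the required C9 configuration, and C8 can equilibrate to the equatorial methyl. On step economy and convergence this alternative is the better plan. The migration regiochemistry (CH2 over quaternary C10) is favourable.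
- Against it: A3 is a strained trans-hydrindanone that no cation–olefin cyclization gives directly, so the difficulty moves into the precursor. A4 is hazardous and can insert twice or give an epoxide. The final addition to a ketone flanked by C10 and C8 competes with enolization, and its facial outcome is a bias, not a constraint. Absolute configuration at C3 is as unsolved as in the chosen plan.
- Comparison: the chosen plan is longer but fixes C9 and C10 by chirality transfer; the alternative is shorter and rests on a facial preference.

Alternative 3: The cut is C8–C9. The cyclohexenol A7 would come from the keto alkenyl bromide A6 by an intramolecular Nozaki–Hiyama–Kishi addition of the C8 alkenylchromium to the C9 ketone.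
- In its favour: the conditions are mild and non-basic, and the most hindered ring bond is closed intramolecularly. The C7=C8 alkene beside the C9 hydroxyl would allow a hydroxyl-directed hydrogenation that puts H8 cis to O9; on control of C8 it is the equal of the chosen plan.
- Against it: ketones, especially on a quaternary carbon, are poor acceptors in this reaction, and alkenyl bromides are sluggish. Low-valent metal may reduce the secondary alkyl bromide. The C9 configuration depends on the rotamer of a free acyl group. A6 already contains quaternary C10 next to C5, so the hardest centre is not made by the key step.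
- Comparison: the chosen plan creates C9 and C10 in one event from C6; the alternative needs C10 beforehand and the same side-chain unmasking, so its step count is no lower.

Key step: step 10

## Route

Step 1
Reactants: 1 geraniol; 2 di-tert-butyl dicarbonate
Product: 3 tert-butyl (2E)-3,7-dimethylocta-2,6-dien-1-yl carbonate (geranyl tert-butyl carbonate)
Conditions: n-BuLi (1.05 equiv), THF, −78 °C; 2 (1.1 equiv), −78 °C to rt; aq. NH4Cl
Reagents that add atoms: di-tert-butyl dicarbonate (2), CC(C)(C)OC(=O)OC(=O)OC(C)(C)C
Why: O-Acylation of the lithium alkoxide by the dicarbonate (formation of a mixed tert-butyl carbonate); the preformed alkoxide should avoid the symmetrical carbonate, and neither alkene is touched.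

Step 2
Reactants: 3 tert-butyl (2E)-3,7-dimethylocta-2,6-dien-1-yl carbonate
Product: 4 rac-(4aS,6R,8aR)-6-bromo-5,5,8a-trimethylhexahydro-4H-1,3-benzodioxin-2-one
Conditions: Et2SBr·SbCl5Br (BDSB, 1.1 equiv), MeNO2, −25 °C, 5 min; aq. NaHCO3/Na2SO3
Reagents that add atoms: bromodiethylsulfonium bromopentachloroantimonate (BDSB), CC[S+](Br)CC.Cl[Sb-](Cl)(Cl)(Cl)(Cl)Br
Why: Bromonium-induced cation–olefin cyclization ended by a tert-butyl carbonate: anti addition of Br and C5 across the terminal alkene through a chair should place Br equatorial, and anti addition of C4 and the carbonyl oxygen across the E alkene should give the trans-fused cyclic carbonate with loss of 2-methylpropene. Capture of the C10 cation by oxygen in place of proton loss means that one compound is formed. It is racemic; C3 is resolved in step 5, and the C5 and C10 centres are erased in step 4.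

Step 3
Reactants: 4 rac-(4aS,6R,8aR)-6-bromo-5,5,8a-trimethylhexahydro-4H-1,3-benzodioxin-2-one
Product: 5 rac-(1R,2S,4R)-4-bromo-2-(hydroxymethyl)-1,3,3-trimethylcyclohexan-1-ol
Conditions: K2CO3 (0.5 equiv), MeOH, 0 °C to rt
Reagents that add atoms: none
Why: Base-catalysed transesterification of the cyclic carbonate with methanol releases the 1,3-diol and dimethyl carbonate. The equatorial bromide has no antiperiplanar hydrogen and sits next to a quaternary carbon, so it should survive carbonate in methanol.

Step 4
Reactants: 5 rac-(1R,2S,4R)-4-bromo-2-(hydroxymethyl)-1,3,3-trimethylcyclohexan-1-ol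
Product: 8 rac-5-bromo-2,6,6-trimethylcyclohex-1-ene-1-carbaldehyde, via hydroxy aldehyde 6 (not isolated), via tertiary mesylate 7 (not isolated)
Conditions: Dess–Martin periodinane, NaHCO3, CH2Cl2, 0 °C to rt; aq. Na2S2O3/NaHCO3 wash, dry; then MsCl (1.5 equiv), Et3N (3 equiv), CH2Cl2, 0 °C; DBU (2 equiv), 0 °C to rt
Reagents that add atoms: none
Why: Dess–Martin oxidation of the primary alcohol (the tertiary one cannot be oxidized), then sulfonylation of the tertiary hydroxyl through sulfene and base-induced β-elimination (aldol-type dehydration, E1cB) should give the conjugated enal. Any non-conjugated alkene formed by ionization of the mesylate should be drawn into conjugation by DBU through the dienolate, the known α- to β-cyclocitral isomerization. C5 and C10 become sp2, leaving C3 as the only (racemic) stereocentre.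

Step 5
Reactants: 8 rac-5-bromo-2,6,6-trimethylcyclohex-1-ene-1-carbaldehyde; 9 allylmagnesium bromide
Product: 10 (1R)-1-[(5R)-5-bromo-2,6,6-trimethylcyclohex-1-en-1-yl]but-3-en-1-ol
Conditions: (+)-Ipc2BOMe (from (−)-α-pinene), 9, Et2O, 0 °C, then −78 °C; 8, −78 to −20 °C; NaOH, H2O2; chromatography (C3 epimer removed)
Reagents that add atoms: allylmagnesium bromide (9), C=CC[Mg]Br
Why: Brown asymmetric allylboration through a chair Zimmerman–Traxler transition state; this antipode of the reagent (the one that turns benzaldehyde into (R)-1-phenylbut-3-en-1-ol) should deliver allyl to the Re face and set the carbinol carbon C6 as R in both enantiomers of 8. The (5R) enantiomer of 8 gives 10 and the (5S) enantiomer gives the C3 epimer of 10; the two are diastereomers, and removing the epimer here fixes C3 as R.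

Step 6
Reactants: 10 (1R)-1-[(5R)-5-bromo-2,6,6-trimethylcyclohex-1-en-1-yl]but-3-en-1-ol; 11 acryloyl chloride
Product: 12 (1R)-1-[(5R)-5-bromo-2,6,6-trimethylcyclohex-1-en-1-yl]but-3-en-1-yl prop-2-enoate
Conditions: iPr2NEt, DMAP (cat.), CH2Cl2, −20 to 0 °C
Reagents that add atoms: acryloyl chloride (11), C=CC(=O)Cl
Why: O-Acylation of the secondary alcohol; the C–O bond of the stereocentre is not touched.

Step 7
Reactants: 12 (1R)-1-[(5R)-5-bromo-2,6,6-trimethylcyclohex-1-en-1-yl]but-3-en-1-yl prop-2-enoate
Product: 13 (6R)-6-[(5R)-5-bromo-2,6,6-trimethylcyclohex-1-en-1-yl]-5,6-dihydro-2H-pyran-2-one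
Conditions: second-generation Grubbs catalyst (H2IMes)(PCy3)Cl2Ru=CHPh (5 mol %), CH2Cl2 (5 mM), 40 °C
Reagents that add atoms: none
Why: Ring-closing metathesis of the acrylate with the terminal alkene gives the unsaturated δ-lactone; the tetrasubstituted ring A alkene is too hindered to take part.

Step 8
Reactants: 13 (6R)-6-[(5R)-5-bromo-2,6,6-trimethylcyclohex-1-en-1-yl]-5,6-dihydro-2H-pyran-2-one
Product: 14 (4S,6R)-6-[(5R)-5-bromo-2,6,6-trimethylcyclohex-1-en-1-yl]-4-methyloxan-2-one
Conditions: MeLi (2 equiv), CuI (1 equiv), Et2O, 0 °C; 13, −78 to −40 °C; aq. NH4Cl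
Reagents that add atoms: lithium dimethylcuprate, [Li+].C[Cu-]C (made from methyllithium, [Li]C, and CuI)
Why: Conjugate addition of the cuprate to the unsaturated lactone; axial delivery anti to the C6 substituent should give the 4,6-trans lactone and so set C8 (4S). The hindered secondary bromide should not couple at this temperature.

Step 9
Reactants: 14 (4S,6R)-6-[(5R)-5-bromo-2,6,6-trimethylcyclohex-1-en-1-yl]-4-methyloxan-2-one
Product: 15 (3R,4S,6R)-6-[(5R)-5-bromo-2,6,6-trimethylcyclohex-1-en-1-yl]-3-hydroxy-4-methyloxan-2-one
Conditions: KN(SiMe3)2, THF, −78 °C; 3-phenyl-2-(phenylsulfonyl)oxaziridine, −78 °C; aq. NH4Cl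
Reagents that add atoms: 3-phenyl-2-(phenylsulfonyl)oxaziridine, O=S(=O)(c1ccccc1)N1OC1c1ccccc1
Why: Enolate α-hydroxylation with an N-sulfonyloxaziridine; attack anti to the C4 methyl should give the 3,4-trans alcohol. This centre becomes sp2 again in step 10, so either epimer serves.

Step 10
Reactants: 15 (3R,4S,6R)-6-[(5R)-5-bromo-2,6,6-trimethylcyclohex-1-en-1-yl]-3-hydroxy-4-methyloxan-2-one
Product: 19 (3R,8S,9R,10R)-3-bromo-9-hydroxydrim-5-en-11-oic acid, via silylated lactone 16 (not isolated), via bis-silyl ketene acetal 17 (not isolated), via bis-silyl ester 18 (not isolated)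
Conditions: Me3SiCl, Et3N, THF, 0 °C; KN(SiMe3)2, Me3SiCl, THF–toluene, −78 °C to rt; toluene, 110 °C (sealed); then K2CO3, MeOH–H2O, rt, acidify to pH 4 (citric acid)
Reagents that add atoms: none
Why: Silylation of O9 and enolization give ketene acetal 17, whose C9=C11–O–C6–C5=C10 array should undergo a concerted, suprafacial [3,3] shift on heating (Ireland–Claisen): C9–C10 forms, C6–O breaks, C11 becomes a silyl carboxylate and the alkene moves to C5=C6. The closest known reaction type is the Ireland–Claisen rearrangement of silyl ketene acetals of 6-alkenyl δ-lactones to cyclohexenecarboxylic acids, and of α-oxygenated (glycolate, dioxanone) ketene acetals. Ring B closes by ring exchange: the six-membered lactone gives up the O–C11 unit and takes in C5–C10, so the ring size stays six, and the C7–C8 tether forces a boat, bicyclo[2.2.2]-like transition state with bridges C11–O, C7–C8 and C5–C10 between C9 and C6. C9 is controlled by C6: the alkene can reach C9 only on the lactone face that carries it, so C11 stays on the face from which the oxygen leaves and O9 turns to the other face (9R). C10 is controlled by the fixed geometry of the ring alkene together with the suprafacial course, which puts C1 on the side of C11 and C20 on the side of O9 (10R). C8 is untouched and, being trans to ring A in 15, ends cis to C11; the old C9 configuration is erased and the ketene acetal geometry is fixed by the ring, so neither needs control. The step needs the [3,3] shift to outrun ionization and elimination of the allylic C6–O bond; the tether, the irreversible formation of the carboxyl group and a neutral medium should secure this, although two fully substituted termini and the allylic strain between C7 and C20 mean that 110–140 °C will be needed.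

Step 11
Reactants: 19 (3R,8S,9R,10R)-3-bromo-9-hydroxydrim-5-en-11-oic acid
Product: 20 (3R,8S,9R,10R)-3-bromodrim-5-ene-9,11-diol
Conditions: LiAlH4, THF, 0 to 40 °C; Fieser work-up
Reagents that add atoms: none
Why: Hydride reduction of the carboxylic acid to the primary alcohol; the hindered trisubstituted alkene is inert, and the neopentyl-type secondary bromide should be displaced by hydride far more slowly than the carboxylate is reduced.

Step 12
Reactants: 20 (3R,8S,9R,10R)-3-bromodrim-5-ene-9,11-diol
Product: 21 (3R,5S,8S,9R,10R)-3-bromodrimane-9,11-diol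
Conditions: Mn(dpm)3 (10 mol %), PhSiH3, tBuOOH, iPrOH, rt; K2CO3/MeOH work-up
Reagents that add atoms: none
Why: Mukaiyama-type hydrogen-atom-transfer hydrogenation: H adds to C6 to give the tertiary C5 radical, which should take its hydrogen on the face opposite to the axial C20 and the axial C4 methyl. This gives the trans ring fusion (5S), the thermodynamic isomer; hydroxyl groups and alkyl bromides are tolerated by this radical manifold.

Step 13
Reactants: 21 (3R,5S,8S,9R,10R)-3-bromodrimane-9,11-diol
Product: 23 (3R,5S,8S,9R,10R)-3-bromo-9,11-epoxydrimane, via primary tosylate 22 (not isolated)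
Conditions: NaH (2.5 equiv), N-tosylimidazole (1.1 equiv), THF, 0 °C to rt
Reagents that add atoms: none
Why: Selective sulfonylation of the primary alkoxide and intramolecular Williamson closure by the tertiary alkoxide (one-flask diol-to-epoxide conversion); the C9–O bond is not broken, so C9 keeps its configuration.

Step 14
Reactants: 23 (3R,5S,8S,9R,10R)-3-bromo-9,11-epoxydrimane; 24 1-(trimethylsilyl)propyne
Product: 27 (3R,5S,8S,9R,10R)-3-bromo-9-(triethylsilyloxy)-15,16-dinorlabd-13-yne, via silylalkyne carbinol 25 (not isolated), via bis-silyl alkyne 26 (not isolated)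
Conditions: 24, n-BuLi, TMEDA, THF, −78 to −20 °C; 23, DMPU, −20 °C to rt; Et3SiOTf, −78 to 0 °C; then K2CO3, MeOH, rt
Reagents that add atoms: 1-(trimethylsilyl)propyne (24), CC#C[Si](C)(C)C; triethylsilyl trifluoromethanesulfonate, CC[Si](CC)(CC)OS(=O)(=O)C(F)(F)F
Why: SN2 opening of the epoxide at its unsubstituted carbon C11 by lithiated 1-(trimethylsilyl)propyne (propargylation; the silyl group suppresses the allenyl product). The tertiary alkoxide is trapped as its triethylsilyl ether, and methanolic carbonate should remove only the alkynyl silyl group; O9 is thereby masked for steps 15–17.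

Step 15
Reactants: 27 (3R,5S,8S,9R,10R)-3-bromo-9-(triethylsilyloxy)-15,16-dinorlabd-13-yne
Product: 29 (13E)-(3R,5S,8S,9R,10R)-3-bromo-9-(triethylsilyloxy)labd-13-en-15-ol, via alkenylalane 28 (not isolated)
Conditions: Me3Al (3 equiv), Cp2ZrCl2 (0.5 equiv), H2O (1 equiv), CH2Cl2, −20 °C; then n-BuLi, −78 °C; (CH2O)n, THF, −78 °C to rt; aq. KNaC4H4O6 (potassium sodium tartrate)
Reagents that add atoms: trimethylaluminium, C[Al](C)C; paraformaldehyde (as formaldehyde), C=O
Why: Zirconium-catalysed methylalumination of the terminal alkyne (Negishi carboalumination; syn addition, methyl to C13 and aluminium to C14), followed by hydroxymethylation of the alkenyl aluminate with formaldehyde with retention. This should give the E allylic alcohol; the short, cold, water-accelerated protocol limits exposure of the bromide to the Lewis acid.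

Step 16
Reactants: 29 (13E)-(3R,5S,8S,9R,10R)-3-bromo-9-(triethylsilyloxy)labd-13-en-15-ol
Product: 30 (3R,5S,8S,9R,10R,13R,14R)-3-bromo-13,14-epoxy-9-(triethylsilyloxy)labdan-15-ol
Conditions: Ti(OiPr)4 (10 mol %), D-(−)-diethyl tartrate (12 mol %), tBuOOH, 4 Å sieves, CH2Cl2, −20 °C
Reagents that add atoms: tert-butyl hydroperoxide, CC(C)(C)OO
Why: Sharpless asymmetric epoxidation; with D-(−)-tartrate the E allylic alcohol should give the (13R,14R)-epoxide, the mirror-image series of the (2S,3S)-epoxide that geraniol gives with L-(+)-tartrate. This fixes C13 by reagent control, and with O9 silylated no hydroxyl can open the epoxide.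

Step 17
Reactants: 30 (3R,5S,8S,9R,10R,13R,14R)-3-bromo-13,14-epoxy-9-(triethylsilyloxy)labdan-15-ol
Product: 32 (3R,5S,8S,9R,10R,13R)-3-bromo-9-(triethylsilyloxy)labd-14-en-13-ol, via epoxy iodide 31 (not isolated)
Conditions: PPh3, I2, imidazole, THF, 0 °C; then Zn dust, EtOH, 60 °C
Reagents that add atoms: none
Why: Phosphine–iodine iodination of the primary alcohol, then zinc-mediated reductive β-elimination of the epoxy iodide (1,3-transposition of a 2,3-epoxy alcohol). C14–O breaks and C13–O is kept, so the tertiary allylic alcohol should be 13R; unactivated alkyl bromides do not insert zinc under these conditions.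

Step 18
Reactants: 32 (3R,5S,8S,9R,10R,13R)-3-bromo-9-(triethylsilyloxy)labd-14-en-13-ol
Product: 33 (3R,5S,8S,9R,10R,13R)-3-bromolabd-14-ene-9,13-diol
Conditions: Bu4NF, THF, rt to 40 °C
Reagents that add atoms: none
Why: Fluoride cleavage of the tertiary triethylsilyl ether; no acid is present, so the 9,13-diol cannot close to the 9,13-ether and the allylic carbinol cannot ionize.

## Compound list

1 | geraniol, (2E)-3,7-dimethylocta-2,6-dien-1-ol | OC/C=C(\C)CCC=C(C)C | starting material
2 | di-tert-butyl dicarbonate | CC(C)(C)OC(=O)OC(=O)OC(C)(C)C | starting material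
3 | tert-butyl (2E)-3,7-dimethylocta-2,6-dien-1-yl carbonate (geranyl tert-butyl carbonate) | CC(C)(C)OC(=O)OC/C=C(\C)CCC=C(C)C | intermediate
4 | rac-(4aS,6R,8aR)-6-bromo-5,5,8a-trimethylhexahydro-4H-1,3-benzodioxin-2-one (racemate, one enantiomer drawn) | O=C1OC[C@@H]2C(C)(C)[C@H](Br)CC[C@@]2(C)O1 | intermediate
5 | rac-(1R,2S,4R)-4-bromo-2-(hydroxymethyl)-1,3,3-trimethylcyclohexan-1-ol (racemate, one enantiomer drawn) | OC[C@@H]1C(C)(C)[C@H](Br)CC[C@@]1(C)O | intermediate
6 | rac-(1R,3R,6R)-3-bromo-6-hydroxy-2,2,6-trimethylcyclohexane-1-carbaldehyde (racemate, one enantiomer drawn) | O=C[C@@H]1C(C)(C)[C@H](Br)CC[C@@]1(C)O | intermediate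
7 | rac-(1R,2R,4R)-4-bromo-2-formyl-1,3,3-trimethylcyclohexyl methanesulfonate (racemate, one enantiomer drawn) | O=C[C@@H]1C(C)(C)[C@H](Br)CC[C@@]1(C)OS(C)(=O)=O | intermediate
8 | rac-5-bromo-2,6,6-trimethylcyclohex-1-ene-1-carbaldehyde (racemate) | O=CC1=C(C)CCC(Br)C1(C)C | intermediate
9 | allylmagnesium bromide | C=CC[Mg]Br | starting material
10 | (1R)-1-[(5R)-5-bromo-2,6,6-trimethylcyclohex-1-en-1-yl]but-3-en-1-ol | O[C@H](CC=C)C1=C(C)CC[C@@H](Br)C1(C)C | intermediate
11 | acryloyl chloride | C=CC(=O)Cl | starting material
12 | (1R)-1-[(5R)-5-bromo-2,6,6-trimethylcyclohex-1-en-1-yl]but-3-en-1-yl prop-2-enoate | C=CC(=O)O[C@H](CC=C)C1=C(C)CC[C@@H](Br)C1(C)C | intermediate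
13 | (6R)-6-[(5R)-5-bromo-2,6,6-trimethylcyclohex-1-en-1-yl]-5,6-dihydro-2H-pyran-2-one | O=C1O[C@H](CC=C1)C2=C(C)CC[C@@H](Br)C2(C)C | intermediate
14 | (4S,6R)-6-[(5R)-5-bromo-2,6,6-trimethylcyclohex-1-en-1-yl]-4-methyloxan-2-one | O=C1O[C@H](C[C@H](C)C1)C2=C(C)CC[C@@H](Br)C2(C)C | intermediate
15 | (3R,4S,6R)-6-[(5R)-5-bromo-2,6,6-trimethylcyclohex-1-en-1-yl]-3-hydroxy-4-methyloxan-2-one | O=C1O[C@H](C[C@H](C)[C@H]1O)C2=C(C)CC[C@@H](Br)C2(C)C | intermediate
16 | (3R,4S,6R)-6-[(5R)-5-bromo-2,6,6-trimethylcyclohex-1-en-1-yl]-4-methyl-3-(trimethylsilyloxy)oxan-2-one | O=C1O[C@H](C[C@H](C)[C@H]1O[Si](C)(C)C)C2=C(C)CC[C@@H](Br)C2(C)C | intermediate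
17 | (4S,6R)-6-[(5R)-5-bromo-2,6,6-trimethylcyclohex-1-en-1-yl]-4-methyl-2,3-bis(trimethylsilyloxy)-5,6-dihydro-4H-pyran | C[Si](C)(C)OC1=C(O[Si](C)(C)C)[C@@H](C)C[C@@H](O1)C2=C(C)CC[C@@H](Br)C2(C)C | intermediate
18 | trimethylsilyl (3R,8S,9R,10R)-3-bromo-9-(trimethylsilyloxy)drim-5-en-11-oate | C[Si](C)(C)OC(=O)[C@@]1(O[Si](C)(C)C)[C@@H](C)CC=C2C(C)(C)[C@H](Br)CC[C@]21C | intermediate
19 | (3R,8S,9R,10R)-3-bromo-9-hydroxydrim-5-en-11-oic acid | OC(=O)[C@@]1(O)[C@@H](C)CC=C2C(C)(C)[C@H](Br)CC[C@]21C | intermediate
20 | (3R,8S,9R,10R)-3-bromodrim-5-ene-9,11-diol | OC[C@@]1(O)[C@@H](C)CC=C2C(C)(C)[C@H](Br)CC[C@]21C | intermediate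
21 | (3R,5S,8S,9R,10R)-3-bromodrimane-9,11-diol | OC[C@@]1(O)[C@@H](C)CC[C@@H]2C(C)(C)[C@H](Br)CC[C@]21C | intermediate
22 | (3R,5S,8S,9R,10R)-3-bromo-9-hydroxydriman-11-yl 4-methylbenzenesulfonate | Cc1ccc(cc1)S(=O)(=O)OC[C@@]1(O)[C@@H](C)CC[C@@H]2C(C)(C)[C@H](Br)CC[C@]21C | intermediate
23 | (3R,5S,8S,9R,10R)-3-bromo-9,11-epoxydrimane | C1O[C@@]12[C@@H](C)CC[C@@H]3C(C)(C)[C@H](Br)CC[C@]32C | intermediate
24 | 1-(trimethylsilyl)propyne | CC#C[Si](C)(C)C | starting material
25 | (3R,5S,8S,9R,10R)-3-bromo-14-(trimethylsilyl)-15,16-dinorlabd-13-yn-9-ol | C[Si](C)(C)C#CCC[C@@]1(O)[C@@H](C)CC[C@@H]2C(C)(C)[C@H](Br)CC[C@]21C | intermediate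
26 | (3R,5S,8S,9R,10R)-3-bromo-9-(triethylsilyloxy)-14-(trimethylsilyl)-15,16-dinorlabd-13-yne | C[Si](C)(C)C#CCC[C@@]1(O[Si](CC)(CC)CC)[C@@H](C)CC[C@@H]2C(C)(C)[C@H](Br)CC[C@]21C | intermediate
27 | (3R,5S,8S,9R,10R)-3-bromo-9-(triethylsilyloxy)-15,16-dinorlabd-13-yne | C#CCC[C@@]1(O[Si](CC)(CC)CC)[C@@H](C)CC[C@@H]2C(C)(C)[C@H](Br)CC[C@]21C | intermediate
28 | [(13E)-(3R,5S,8S,9R,10R)-3-bromo-9-(triethylsilyloxy)-15-norlabd-13-en-14-yl]dimethylalane | C[Al](C)/C=C(\C)CC[C@@]1(O[Si](CC)(CC)CC)[C@@H](C)CC[C@@H]2C(C)(C)[C@H](Br)CC[C@]21C | intermediate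
29 | (13E)-(3R,5S,8S,9R,10R)-3-bromo-9-(triethylsilyloxy)labd-13-en-15-ol | OC/C=C(\C)CC[C@@]1(O[Si](CC)(CC)CC)[C@@H](C)CC[C@@H]2C(C)(C)[C@H](Br)CC[C@]21C | intermediate
30 | (3R,5S,8S,9R,10R,13R,14R)-3-bromo-13,14-epoxy-9-(triethylsilyloxy)labdan-15-ol | OC[C@H]1O[C@]1(C)CC[C@@]2(O[Si](CC)(CC)CC)[C@@H](C)CC[C@@H]3C(C)(C)[C@H](Br)CC[C@]32C | intermediate
31 | (3R,5S,8S,9R,10R,13R,14S)-3-bromo-13,14-epoxy-15-iodo-9-(triethylsilyloxy)labdane | IC[C@H]1O[C@]1(C)CC[C@@]2(O[Si](CC)(CC)CC)[C@@H](C)CC[C@@H]3C(C)(C)[C@H](Br)CC[C@]32C | intermediate
32 | (3R,5S,8S,9R,10R,13R)-3-bromo-9-(triethylsilyloxy)labd-14-en-13-ol | C=C[C@](C)(O)CC[C@@]1(O[Si](CC)(CC)CC)[C@@H](C)CC[C@@H]2C(C)(C)[C@H](Br)CC[C@]21C | intermediate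
33 | (3R,5S,8S,9R,10R,13R)-3-bromolabd-14-ene-9,13-diol | C=C[C@](C)(O)CC[C@@]1(O)[C@@H](C)CC[C@@H]2C(C)(C)[C@H](Br)CC[C@]21C | target

## Step count and least certain steps

Total: 18 steps. Longest linear sequence: 18 steps from 1 (2, 9, 11 and 24 are bought). Every stereocentre is accounted for: C3 in steps 2 and 5, C6 (relay) in step 5, C8 in step 8, C9 and C10 in step 10, C5 in step 12, C13 in step 16.

Step 10 (key step). What may go wrong: the hindered ketene acetal may fail to reach the boat transition state before the allylic C6–O bond ionizes and the lactone is lost by elimination to a diene acid. The two fully substituted termini and the clash between C7 and C20 make this the most demanding step. Fallback, from 14 to 23: the oxygen is left off the α-carbon so that the ketene acetal is less substituted, and C9 is brought to its final state afterwards by a carbonyl addition. 14 is converted with KN(SiMe3)2 and Me3SiCl into the unsubstituted silyl ketene acetal F1, which should rearrange on heating to the silyl ester F2 and, after hydrolysis, give the C9–H acid F3. Oxygenation of the carboxylate dianion (LDA, then O2) gives the α-hydroperoxy acid F4, which fragments with loss of CO2 to the nor-ketone F5. Dimethylsulfonium methylide should add to F5 on the face opposite to C20 (Corey–Chaykovsky epoxidation), which places C11 trans and O9 cis to C20 and gives the unsaturated spiro-epoxide F6. Hydrogen-atom-transfer hydrogenation as in step 12 then returns to 23.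

Step 5. What may go wrong: incomplete chromatographic separation of the two C3 epimers, whose stereocentres are 1,4-related across an sp2 carbon and may give very similar polarity; erosion of facial control on the hindered enal is a second concern. Fallback, from 8 to 10: the enantiomers of 8 are split before the addition by preparative chromatography on a chiral stationary phase (supercritical CO2, amylose tris(3,5-dimethylphenylcarbamate)). The single enantiomer (5R)-5-bromo-2,6,6-trimethylcyclohex-1-ene-1-carbaldehyde F7 then gives 10 alone under the conditions of step 5.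

Step 14. What may go wrong: slow substitution at C11 of the hindered spiro-epoxide, so that base-induced isomerization of the epoxide to an allylic alcohol or incomplete silylation of the very hindered alkoxide competes. Fallback, from 23 to 29: a softer carbon nucleophile is used and the allylic alcohol is built by olefination. Allylmagnesium bromide 9 with CuI (10 mol %) opens 23 at C11, and trapping with Et3SiOTf gives the butenyl silyl ether F8. Wacker oxidation (PdCl2, CuCl, O2, DMF–H2O) gives the methyl ketone F9. Horner–Wadsworth–Emmons reaction with triethyl phosphonoacetate gives the E enoate F10 (the Z isomer is removed), and iBu2AlH reduction returns to 29.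

Step 15. What may go wrong: ionization or rearrangement of the neopentyl-type bromide, or loss of the tertiary silyl ether, under the Lewis-acidic aluminium–zirconium mixture; incomplete capture of the alkenylalane by formaldehyde would end in protonation to the 2-methylalkene. Fallback, from 27 to 29: the trisubstituted alkene is set by hydroalumination and cuprate coupling. Deprotonation of 27 (n-BuLi) and addition to paraformaldehyde give the propargylic alcohol F11. Trans-hydroalumination with NaAlH2(OCH2CH2OMe)2 and iodination give the Z iodoalkene F12, and coupling with Me2CuLi (lithium dimethylcuprate), with retention, returns to 29.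

## Further compounds

F1 | step 10 | (4S,6R)-6-[(5R)-5-bromo-2,6,6-trimethylcyclohex-1-en-1-yl]-4-methyl-2-(trimethylsilyloxy)-5,6-dihydro-4H-pyran | C[Si](C)(C)OC1=C[C@@H](C)C[C@@H](O1)C2=C(C)CC[C@@H](Br)C2(C)C
F2 | step 10 | trimethylsilyl (3R,8S,9S,10S)-3-bromodrim-5-en-11-oate | C[Si](C)(C)OC(=O)[C@H]1[C@@H](C)CC=C2C(C)(C)[C@H](Br)CC[C@]21C
F3 | step 10 | (3R,8S,9S,10S)-3-bromodrim-5-en-11-oic acid | OC(=O)[C@H]1[C@@H](C)CC=C2C(C)(C)[C@H](Br)CC[C@]21C
F4 | step 10 | (3R,8S,9S,10R)-3-bromo-9-hydroperoxydrim-5-en-11-oic acid | OC(=O)[C@]1(OO)[C@@H](C)CC=C2C(C)(C)[C@H](Br)CC[C@]21C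
F5 | step 10 | (3R,8S,10R)-3-bromo-11-nordrim-5-en-9-one | O=C1[C@@H](C)CC=C2C(C)(C)[C@H](Br)CC[C@]21C
F6 | step 10 | (3R,8S,9R,10R)-3-bromo-9,11-epoxydrim-5-ene | C1O[C@@]12[C@@H](C)CC=C3C(C)(C)[C@H](Br)CC[C@]32C
F7 | step 5 | (5R)-5-bromo-2,6,6-trimethylcyclohex-1-ene-1-carbaldehyde | O=CC1=C(C)CC[C@@H](Br)C1(C)C
F8 | step 14 | (3R,5S,8S,9R,10R)-3-bromo-9-(triethylsilyloxy)-15,16-dinorlabd-13-ene | C=CCC[C@@]1(O[Si](CC)(CC)CC)[C@@H](C)CC[C@@H]2C(C)(C)[C@H](Br)CC[C@]21C
F9 | step 14 | (3R,5S,8S,9R,10R)-3-bromo-9-(triethylsilyloxy)-14,15-dinorlabdan-13-one | CC(=O)CC[C@@]1(O[Si](CC)(CC)CC)[C@@H](C)CC[C@@H]2C(C)(C)[C@H](Br)CC[C@]21C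
F10 | step 14 | ethyl (13E)-(3R,5S,8S,9R,10R)-3-bromo-9-(triethylsilyloxy)labd-13-en-15-oate | CCOC(=O)/C=C(\C)CC[C@@]1(O[Si](CC)(CC)CC)[C@@H](C)CC[C@@H]2C(C)(C)[C@H](Br)CC[C@]21C
F11 | step 15 | (3R,5S,8S,9R,10R)-3-bromo-9-(triethylsilyloxy)-16-norlabd-13-yn-15-ol | OCC#CCC[C@@]1(O[Si](CC)(CC)CC)[C@@H](C)CC[C@@H]2C(C)(C)[C@H](Br)CC[C@]21C
F12 | step 15 | (13Z)-(3R,5S,8S,9R,10R)-3-bromo-13-iodo-9-(triethylsilyloxy)-16-norlabd-13-en-15-ol | OC/C=C(\I)CC[C@@]1(O[Si](CC)(CC)CC)[C@@H](C)CC[C@@H]2C(C)(C)[C@H](Br)CC[C@]21C
A1 | alternative 1 | (3R,5S,8S,13R)-3-bromo-15-[(tert-butyldimethylsilyl)oxy]-13-[(triethylsilyl)oxy]-9,10-secolabd-10(20)-en-9-one | CC(C)(C)[Si](C)(C)OCC[C@](C)(O[Si](CC)(CC)CC)CCC(=O)[C@@H](C)CC[C@H]1C(=C)CC[C@@H](Br)C1(C)C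
A2 | alternative 1 | (3R,5S,8S,9R,10R,13R)-3-bromo-15-[(tert-butyldimethylsilyl)oxy]-9,20-epoxy-13-[(triethylsilyl)oxy]labdane | CC(C)(C)[Si](C)(C)OCC[C@](C)(O[Si](CC)(CC)CC)CC[C@@]1(O3)[C@@H](C)CC[C@@H]2C(C)(C)[C@H](Br)CC[C@]21C3
A3 | alternative 2 | (3aS,5R,7aR)-5-bromo-4,4,7a-trimethyloctahydro-1H-inden-1-one | O=C1CC[C@@H]2C(C)(C)[C@H](Br)CC[C@]21C
A4 | alternative 2 | diazoethane | CC=[N+]=[N-]
A5 | alternative 2 | (2S,4aS,6R,8aR)-6-bromo-2,5,5,8a-tetramethyloctahydronaphthalen-1(2H)-one | O=C1[C@@H](C)CC[C@@H]2C(C)(C)[C@H](Br)CC[C@]21C
A6 | alternative 3 | (7Z)-(3R,5S,10R,13R)-3,8-dibromo-15-[(tert-butyldimethylsilyl)oxy]-13-[(triethylsilyl)oxy]-8,9-secolabd-7-en-9-one | CC(C)(C)[Si](C)(C)OCC[C@](C)(O[Si](CC)(CC)CC)CCC(=O)[C@]1(C)CC[C@@H](Br)C(C)(C)[C@H]1C/C=C(\Br)C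
A7 | alternative 3 | (3R,5S,9R,10R,13R)-3-bromo-15-[(tert-butyldimethylsilyl)oxy]-13-[(triethylsilyl)oxy]labd-7-en-9-ol | CC(C)(C)[Si](C)(C)OCC[C@](C)(O[Si](CC)(CC)CC)CC[C@@]1(O)C(C)=CC[C@@H]2C(C)(C)[C@H](Br)CC[C@]21C
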